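**Plan**

- Retrosynthesis: the two O-benzyl groups on O5 and O7 come off first, and the prenyl chain is cut back to an allyl group (cross-metathesis). The C4–C4a bond of ring C is then cut, giving a 3-aryloxy-2-arylacrylic acid. Behind it lie the vinyl C2–O1 bond (phenoxide plus enol tosylate), the C2–C3 bond (formylation of an arylacetate) and the aryl–allyl bond (Claisen rearrangement).
- Forward order: ring B is elaborated on homovanillic acid (ester, O-allyl, Claisen shift to C5', O-methyl). C2 is added as a formyl group, ring A is joined through O1 by addition–elimination, and ring C is closed last by acylation at C4a. Metathesis to the prenyl group and debenzylation finish the synthesis.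
- Enabling feature: the carbon that becomes C4a has O1 on one neighbour (C8a), O5 on the other (C5) and O7 across the ring. In a symmetrical 3,5-bis(benzyloxy)phenyl enol ether, both carbons next to the ether oxygen are therefore identical and activated by three oxygen donors.
- Stereochemistry: the target has no stereocentre and its prenyl alkene has no geometry. The enol ether double bond of the precursor becomes the endocyclic C2=C3 bond, so its geometry is erased.

Key step: step 9

Remark on the chemistry: compounds 8, 9, 11, 12 and 13 are drawn and named as Z isomers (carbonyl group and C3 oxygen on the same side). This is the geometry that chelation-controlled tosylation and a stereoretentive addition–elimination should deliver. Compound 8 is in equilibrium with its aldehyde tautomer. E-configured material from steps 6 to 8 would be carried on, because step 9 is expected to converge both geometries.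

**Route**

Step 1
Reactants: 1 4-hydroxy-3-methoxyphenylacetic acid (homovanillic acid)
Product: 2 methyl 2-(4-hydroxy-3-methoxyphenyl)acetate
Conditions: MeOH, H2SO4 (cat.), reflux
Reagents that add atoms: methanol, CO
Why: Fischer esterification in excess methanol drives the equilibrium to the methyl ester and leaves the phenol free for the next step.

Step 2
Reactants: 2 methyl 2-(4-hydroxy-3-methoxyphenyl)acetate; 3 allyl bromide
Product: 4 methyl 2-(3-methoxy-4-prop-2-enoxyphenyl)acetate
Conditions: K2CO3, acetone, reflux
Reagents that add atoms: none
Why: Williamson ether synthesis, in which K2CO3 deprotonates only the phenol (not the ester α-CH2) and the phenoxide displaces bromide from the allylic halide.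

Step 3
Reactants: 4 methyl 2-(3-methoxy-4-prop-2-enoxyphenyl)acetate
Product: 6 methyl 2-(4-hydroxy-3-methoxy-5-prop-2-enylphenyl)acetate, via ortho-allyl cyclohexadienone 5 (not isolated)
Conditions: PhNEt2, 200 °C
Reagents that add atoms: none
Why: Aromatic Claisen rearrangement, a [3,3] shift that can only deliver the allyl group to the single free ortho carbon (C5, since C3 carries the methoxy group), after which dienone 5 tautomerises to the phenol.

Step 4
Reactants: 6 methyl 2-(4-hydroxy-3-methoxy-5-prop-2-enylphenyl)acetate
Product: 7 methyl 2-(3,4-dimethoxy-5-prop-2-enylphenyl)acetate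
Conditions: MeI, K2CO3, DMF, rt
Reagents that add atoms: iodomethane, CI
Why: Williamson O-methylation of the hindered but acidic phenol under conditions too mild to alkylate the ester α-carbon or to move the allyl double bond.

Step 5
Reactants: 7 methyl 2-(3,4-dimethoxy-5-prop-2-enylphenyl)acetate
Product: 8 methyl (Z)-2-(3,4-dimethoxy-5-prop-2-enylphenyl)-3-hydroxyprop-2-enoate (enol form of the α-formyl ester)
Conditions: HCO2Me, NaH, THF, 0 °C to rt; then cold 1 M HCl
Reagents that add atoms: methyl formate, COC=O
Why: Crossed Claisen condensation (C-formylation) of the arylacetate, driven by formation of the stabilised sodium enolate of the product, with methyl formate chosen to match the methyl ester so that transesterification is invisible.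

Step 6
Reactants: 8 methyl (Z)-2-(3,4-dimethoxy-5-prop-2-enylphenyl)-3-hydroxyprop-2-enoate
Product: 9 methyl (Z)-2-(3,4-dimethoxy-5-prop-2-enylphenyl)-3-(4-methylphenyl)sulfonyloxyprop-2-enoate
Conditions: TsCl, TMEDA, LiCl, EtOAc, 0 °C
Reagents that add atoms: 4-methylbenzenesulfonyl chloride, Cc1ccc(cc1)S(=O)(=O)Cl
Why: O-sulfonylation of the enolised α-formyl ester, in which lithium chelation between the ester carbonyl and the enolate oxygen should fix the Z geometry and turn C3 into a vinylogous acyl electrophile.

Step 7
Reactants: 9 methyl (Z)-2-(3,4-dimethoxy-5-prop-2-enylphenyl)-3-(4-methylphenyl)sulfonyloxyprop-2-enoate; 10 3,5-bis(benzyloxy)phenol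
Product: 11 methyl (Z)-3-[3,5-bis(benzyloxy)phenoxy]-2-(3,4-dimethoxy-5-prop-2-enylphenyl)prop-2-enoate
Conditions: Cs2CO3, MeCN, rt to 40 °C
Reagents that add atoms: none
Why: Vinylic nucleophilic substitution by addition–elimination, in which the caesium phenoxide adds to C3 of the β-sulfonyloxyacrylate and the ester-stabilised carbanion expels tosylate, normally with retention of the alkene geometry.

Step 8
Reactants: 11 methyl (Z)-3-[3,5-bis(benzyloxy)phenoxy]-2-(3,4-dimethoxy-5-prop-2-enylphenyl)prop-2-enoate
Product: 12 (Z)-3-[3,5-bis(benzyloxy)phenoxy]-2-(3,4-dimethoxy-5-prop-2-enylphenyl)prop-2-enoic acid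
Conditions: LiOH, THF/MeOH/H2O, rt; then 1 M HCl to pH 3, 0 °C
Reagents that add atoms: lithium hydroxide, [Li+].[OH-]
Why: Saponification of the methyl ester, the standard way to 3-aryloxyacrylic acids, in which the donor oxygen on C3 makes the vinylogous carbonate a poor Michael acceptor so that hydroxide should attack the ester carbonyl and spare the enol ether and the aryl ethers.

Step 9
Reactants: 12 (Z)-3-[3,5-bis(benzyloxy)phenoxy]-2-(3,4-dimethoxy-5-prop-2-enylphenyl)prop-2-enoic acid
Product: 14 5,7-bis(benzyloxy)-3-(3,4-dimethoxy-5-prop-2-enylphenyl)chromen-4-one, via mixed trifluoroacetic anhydride 13 (not isolated)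
Conditions: (CF3CO)2O (1.2 equiv), CH2Cl2, 0 °C to rt
Reagents that add atoms: none
Why: Trifluoroacetic anhydride converts the acid into mixed anhydride 13, whose acyl group, helped by the trifluoroacetic acid released, reacts as an acylium ion stabilised by the C3 aryloxy oxygen; the nucleophile is C2 (or the identical C6) of the 3,5-bis(benzyloxy)phenoxy ring, and loss of a proton from the arenium ion leaves the new C4–C4a bond. The closest known reaction type is the cyclodehydration of 3-aryloxyacrylic acids to chromones, an intramolecular Friedel–Crafts acylation. Ring C closes as a six-membered ring by electrophilic aromatic substitution, exo with respect to the acyl C=O and with the enol-ether-like C8a=C4a unit inside the new ring (6-(enolendo)-exo-trig). No stereocentre is formed, and the enol ether geometry need not be controlled, because the donor–acceptor (oxocarbenium/ketene) character of the acylium lowers the rotational barrier about C2–C3 so that E-configured material can reach the reactive arrangement. The step needs regioselectivity for a carbon next to the ether oxygen and chemoselectivity over ring trifluoroacetylation: the two ortho carbons are identical by symmetry and triply activated, the carbon between the benzyloxy groups is beyond the reach of the three-atom tether, and the intramolecular acylation should outrun intermolecular reactions when only a slight excess of anhydride is used at 0 °C. The allyl group, the benzyl ethers and the methyl ethers are expected to tolerate trifluoroacetic acid at this temperature, which is why the acid-sensitive prenyl group is installed only afterwards.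

Step 10
Reactants: 14 5,7-bis(benzyloxy)-3-(3,4-dimethoxy-5-prop-2-enylphenyl)chromen-4-one; 15 2-methylbut-2-ene
Product: 16 5,7-bis(benzyloxy)-3-[3,4-dimethoxy-5-(3-methylbut-2-enyl)phenyl]chromen-4-one
Conditions: second-generation Grubbs catalyst RuCl2(=CHPh)(H2IMes)(PCy3) (5 mol %), 2-methylbut-2-ene (excess)/CH2Cl2, 35 °C, sealed vessel
Reagents that add atoms: none
Why: Olefin cross-metathesis, in which the monosubstituted allyl alkene is the only readily metathesised olefin in 14 and excess 2-methylbut-2-ene caps it as the trisubstituted prenyl alkene, while the chromone C2=C3 bond and the benzyl ethers are inert to the ruthenium carbene.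

Step 11
Reactants: 16 5,7-bis(benzyloxy)-3-[3,4-dimethoxy-5-(3-methylbut-2-enyl)phenyl]chromen-4-one
Product: 17 piscerythrinetin, 5,7-dihydroxy-3-[3,4-dimethoxy-5-(3-methylbut-2-enyl)phenyl]chromen-4-one
Conditions: BCl3, C6HMe5, CH2Cl2, −78 °C; then H2O
Reagents that add atoms: none
Why: Lewis-acid O-debenzylation with a cation scavenger, in which BCl3 activates the benzyl ethers (the C5 ether assisted by the C4 carbonyl), pentamethylbenzene traps the benzyl cations by Friedel–Crafts alkylation before they can attack the prenyl alkene, and the two methyl ethers, which have no neighbouring carbonyl, should survive at −78 °C.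

**Compound list**

1 | 4-hydroxy-3-methoxyphenylacetic acid (homovanillic acid) | COc1cc(CC(=O)O)ccc1O | starting material
2 | methyl 2-(4-hydroxy-3-methoxyphenyl)acetate | COC(=O)Cc1ccc(O)c(OC)c1 | intermediate
3 | allyl bromide | C=CCBr | starting material
4 | methyl 2-(3-methoxy-4-prop-2-enoxyphenyl)acetate | COC(=O)Cc1ccc(OCC=C)c(OC)c1 | intermediate
5 | methyl 2-(5-methoxy-4-oxo-3-prop-2-enylcyclohexa-1,5-dien-1-yl)acetate (racemic ortho-dienone) | O=C1C(OC)=CC(CC(=O)OC)=CC1CC=C | intermediate (not isolated)
6 | methyl 2-(4-hydroxy-3-methoxy-5-prop-2-enylphenyl)acetate | COC(=O)Cc1cc(OC)c(O)c(CC=C)c1 | intermediate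
7 | methyl 2-(3,4-dimethoxy-5-prop-2-enylphenyl)acetate | COC(=O)Cc1cc(OC)c(OC)c(CC=C)c1 | intermediate
8 | methyl (Z)-2-(3,4-dimethoxy-5-prop-2-enylphenyl)-3-hydroxyprop-2-enoate | COC(=O)/C(=C\O)c1cc(OC)c(OC)c(CC=C)c1 | intermediate
9 | methyl (Z)-2-(3,4-dimethoxy-5-prop-2-enylphenyl)-3-(4-methylphenyl)sulfonyloxyprop-2-enoate | COC(=O)/C(=C\OS(=O)(=O)c1ccc(C)cc1)c1cc(OC)c(OC)c(CC=C)c1 | intermediate
10 | 3,5-bis(benzyloxy)phenol | Oc1cc(OCc2ccccc2)cc(OCc2ccccc2)c1 | starting material
11 | methyl (Z)-3-[3,5-bis(benzyloxy)phenoxy]-2-(3,4-dimethoxy-5-prop-2-enylphenyl)prop-2-enoate | COC(=O)/C(=C\Oc1cc(OCc2ccccc2)cc(OCc2ccccc2)c1)c1cc(OC)c(OC)c(CC=C)c1 | intermediate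
12 | (Z)-3-[3,5-bis(benzyloxy)phenoxy]-2-(3,4-dimethoxy-5-prop-2-enylphenyl)prop-2-enoic acid | OC(=O)/C(=C\Oc1cc(OCc2ccccc2)cc(OCc2ccccc2)c1)c1cc(OC)c(OC)c(CC=C)c1 | intermediate
13 | (Z)-3-[3,5-bis(benzyloxy)phenoxy]-2-(3,4-dimethoxy-5-prop-2-enylphenyl)prop-2-enoic trifluoroacetic anhydride | O=C(OC(=O)C(F)(F)F)/C(=C\Oc1cc(OCc2ccccc2)cc(OCc2ccccc2)c1)c1cc(OC)c(OC)c(CC=C)c1 | intermediate (not isolated)
14 | 5,7-bis(benzyloxy)-3-(3,4-dimethoxy-5-prop-2-enylphenyl)chromen-4-one | C=CCc1cc(-c2coc3cc(OCc4ccccc4)cc(OCc4ccccc4)c3c2=O)cc(OC)c1OC | intermediate
15 | 2-methylbut-2-ene | CC=C(C)C | starting material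
16 | 5,7-bis(benzyloxy)-3-[3,4-dimethoxy-5-(3-methylbut-2-enyl)phenyl]chromen-4-one | COc1cc(-c2coc3cc(OCc4ccccc4)cc(OCc4ccccc4)c3c2=O)cc(CC=C(C)C)c1OC | intermediate
17 | piscerythrinetin, 5,7-dihydroxy-3-[3,4-dimethoxy-5-(3-methylbut-2-enyl)phenyl]chromen-4-one | COc1cc(-c2coc3cc(O)cc(O)c3c2=O)cc(CC=C(C)C)c1OC | target

**Step count**

Total step count: 11. Longest linear sequence: 11 steps (1 to 17); compounds 3, 10 and 15 enter as purchased materials.

**Steps most likely to fail**

Step 9. Three things may go wrong: intermolecular trifluoroacetylation of the very electron-rich ring A may compete with ring closure, acid may cleave the aryl enol ether before acylation, or E-configured material may rotate too slowly into the reactive geometry. The fallback gives up the enol ether and forms the same C4–C4a bond intermolecularly, then closes ring C at O1–C2 (deoxybenzoin route). It sets out from 7 and 10. Saponification of 7 (LiOH, THF/H2O, then HCl) gives 2-(3,4-dimethoxy-5-prop-2-enylphenyl)acetic acid F1. Friedel–Crafts acylation of phenol 10 with F1 in BF3·OEt2 at moderate temperature, directed ortho to the free hydroxyl, gives 1-[2,4-bis(benzyloxy)-6-hydroxyphenyl]-2-(3,4-dimethoxy-5-prop-2-enylphenyl)ethanone F2. Heating F2 with N,N-dimethylformamide dimethyl acetal in toluene supplies C2 as an enaminone, which cyclises onto the phenol with loss of dimethylamine. The route is rejoined at 14.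

Step 7. The phenoxide may attack the sulfonyl sulfur (sulfonyl transfer back to the enolate of 8) instead of C3, or the ambident phenoxide may react through carbon. The fallback replaces the sulfonate by a vinylic chloride, which can only be attacked at carbon. It sets out from 8. Vilsmeier-type chlorination with oxalyl chloride and catalytic DMF in CH2Cl2 gives methyl (Z)-3-chloro-2-(3,4-dimethoxy-5-prop-2-enylphenyl)prop-2-enoate F3 (geometry not critical). Addition–elimination with phenol 10 and K2CO3 in DMF, optionally with DABCO as nucleophilic catalyst, returns to the route at 11.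

Step 11. Hydrogen chloride or benzyl cations may be captured by the trisubstituted prenyl alkene, or the vicinal methyl ethers may be partly cleaved on warming. The fallback inverts the order of the last two operations so that the Lewis acid only meets the far less basic allyl alkene. It sets out from 14. BCl3 with pentamethylbenzene in CH2Cl2 at −78 °C gives 5,7-dihydroxy-3-(3,4-dimethoxy-5-prop-2-enylphenyl)chromen-4-one F4. Cross-metathesis of F4 with 2-methylbut-2-ene (15) and the second-generation Grubbs catalyst, which tolerates free phenols, then installs the prenyl group. The route is rejoined at 17.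

**Further compounds**

F1 | step 9 | 2-(3,4-dimethoxy-5-prop-2-enylphenyl)acetic acid | OC(=O)Cc1cc(OC)c(OC)c(CC=C)c1
F2 | step 9 | 1-[2,4-bis(benzyloxy)-6-hydroxyphenyl]-2-(3,4-dimethoxy-5-prop-2-enylphenyl)ethanone | O=C(Cc1cc(OC)c(OC)c(CC=C)c1)c1c(O)cc(OCc2ccccc2)cc1OCc1ccccc1
F3 | step 7 | methyl (Z)-3-chloro-2-(3,4-dimethoxy-5-prop-2-enylphenyl)prop-2-enoate | COC(=O)/C(=C\Cl)c1cc(OC)c(OC)c(CC=C)c1
F4 | step 11 | 5,7-dihydroxy-3-(3,4-dimethoxy-5-prop-2-enylphenyl)chromen-4-one | C=CCc1cc(-c2coc3cc(O)cc(O)c3c2=O)cc(OC)c1OC
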